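**Strategy.** Everything rests on cutting the lactone O–C4 bond (numbering from the lactone carbonyl C1 along the chain). C4, the methyl-bearing carbon shared by γ-lactone ring A and 1,2-dioxane ring B, has three carbon neighbours (CH3, C3, C5) that give a nucleophile no useful size contrast, so it is first built as an all-carbon quaternary centre next to a cyclobutanone carbonyl. Baeyer–Villiger ring expansion then, in one operation, slips oxygen between C1 and C4, creates ring A and hands the configuration on unchanged. The precursor is (R)-2-methyl-2-(2-methyleneoctadecyl)cyclobutanone, obtained by catalytic asymmetric decarboxylative allylation; its exocyclic methylene later becomes C6 with its methyl group, and ring B closes by hydroperoxide conjugate addition.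

Key step: step 7

**Numbering.** C1 is the lactone C=O, C2 is CH2, C3 is CH–OO, C4 is C(CH3)–O(lactone), C5 is CH2, C6 is C(CH3)–OO, and C7–C22 form the hexadecyl chain. The target is (3S,4S,6R) in this numbering, which equals (3R,4aS,7aS) in the furo[3,2-c][1,2]dioxine numbering. Rings A and B are cis-fused.

**Assumption.** The PHOX catalyst is taken to show the same sense of induction on the four-membered enolate as on five- to seven-membered ones, where the (S)-ligand gives the (S)-2-allyl-2-methyl ketone. The (R)-ligand is therefore specified: (R)-(CF3)3-t-BuPHOX, which is (R)-4-tert-butyl-2-{2-[bis(4-trifluoromethylphenyl)phosphanyl]-5-(trifluoromethyl)phenyl}-4,5-dihydrooxazole. If chiral analysis showed the opposite sense, the antipodal ligand would be used with no other change.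

**Stereochemical bookkeeping.** C4 keeps one spatial arrangement from the cyclobutanone to the target. Its descriptor reads R in the cyclobutanone and the saturated lactone and S from the selenide onward. This is only because the CIP ranks of C3 and C5 swap.

**Step 1**
Reactants: 1 octadecanal; 2 formaldehyde
Product: 3 2-methyleneoctadecanal
Conditions: 37% aq HCHO, pyrrolidine (10 mol %), EtCO2H (10 mol %), i-PrOH, 45 °C
Reagents that add atoms: formaldehyde (2), C=O
Why: Amine-catalysed Mannich condensation of the enamine of 1 with formaldehyde followed by β-elimination of the amine (organocatalytic α-methylenation) is general for linear aldehydes and stops cleanly because 3 has no α-hydrogen left.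

**Step 2**
Reactants: 3 2-methyleneoctadecanal
Product: 4 2-methyleneoctadecan-1-ol
Conditions: NaBH4, CeCl3·7H2O, MeOH–THF, 0 °C
Reagents that add atoms: none
Why: Luche reduction delivers hydride to the carbonyl carbon only, since the hard cerium-modified alkoxyborohydride avoids conjugate reduction and leaves the 1,1-disubstituted alkene in place.

**Step 3**
Reactants: 5 cyclopentane-1,3-dione
Product: 6 2-diazocyclopentane-1,3-dione
Conditions: 4-AcNHC6H4SO2N3 (p-ABSA), Et3N, MeCN, 0 °C → rt
Reagents that add atoms: 4-acetamidobenzenesulfonyl azide, CC(=O)Nc1ccc(cc1)S(=O)(=O)N=[N+]=[N-]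
Why: Regitz diazo transfer, in which the amine-generated enolate of the strongly acidic 1,3-diketone attacks the terminal nitrogen of the sulfonyl azide and the adduct collapses to the stabilised diazo diketone and the sulfonamide.

**Step 4**
Reactants: 4 2-methyleneoctadecan-1-ol; 6 2-diazocyclopentane-1,3-dione
Product: 8 2-methyleneoctadecyl 2-oxocyclobutane-1-carboxylate, via acylketene 7 (not isolated)
Conditions: PhMe, 180 °C (microwave, sealed vessel, small batches), 6 in slight excess
Reagents that add atoms: none
Why: Thermal Wolff rearrangement expels N2 while a ring CH2 shifts to the diazo carbon, contracting the five-membered ring to acylketene 7, which the primary alcohol 4 captures to give the β-keto ester without any need to acylate a cyclobutanone enolate.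

**Step 5**
Reactants: 8 2-methyleneoctadecyl 2-oxocyclobutane-1-carboxylate; 9 iodomethane
Product: 10 2-methyleneoctadecyl 1-methyl-2-oxocyclobutane-1-carboxylate (racemic)
Conditions: MeI, K2CO3, acetone, 40 °C
Reagents that add atoms: iodomethane (9), CI
Why: Enolate C-alkylation of a β-keto ester with a small soft electrophile under carbonate conditions, which contain no nucleophile able to open the strained ring; the quaternary centre is racemic on purpose because step 6 erases and rebuilds it.

**Step 6**
Reactants: 10 2-methyleneoctadecyl 1-methyl-2-oxocyclobutane-1-carboxylate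
Product: 11 (R)-2-methyl-2-(2-methyleneoctadecyl)cyclobutan-1-one
Conditions: Pd2(dba)3 (2.5 mol %), (R)-(CF3)3-t-BuPHOX (6.5 mol %), PhMe, 20 °C
Reagents that add atoms: none
Why: Decarboxylative asymmetric allylic alkylation (Tsuji type), in which zerovalent palladium ionises the allyl ester, loss of CO2 leaves a prochiral cyclobutanone enolate on the π-allyl–PHOX complex and inner-sphere C–C coupling takes place on the enolate face left open by the tert-butyl oxazoline, so that both enantiomers of 10 converge on (R)-11, C4 is set by the ligand, and the symmetric allyl termini raise no regiochemical question.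

**Step 7**
Reactants: 11 (R)-2-methyl-2-(2-methyleneoctadecyl)cyclobutan-1-one
Product: 13 (R)-5-methyl-5-(2-methyleneoctadecyl)dihydrofuran-2(3H)-one, via Criegee perhydrate 12 (not isolated)
Conditions: 30% aq H2O2, AcOH–THF, 0 °C → rt
Reagents that add atoms: hydrogen peroxide, OO
Why: Hydrogen peroxide adds to the strained and therefore unusually electrophilic carbonyl C1 to give perhydrate 12, whose O–O bond breaks as the antiperiplanar C1–C4 bond shifts to oxygen; this is the Baeyer–Villiger oxidation of a 2,2-disubstituted cyclobutanone, an established entry to γ,γ-disubstituted butyrolactones. Ring A arises by one-atom ring expansion (four to five members through a 1,2-shift) and not by an end-to-end cyclisation, so no closure mode has to be won. No stereocentre is created: the shift is concerted and the migrating carbon keeps its configuration, which converts the all-carbon quaternary centre of 11 into the C4–O stereocentre of the target. Regioselectivity between C4 and the ring methylene C2 is required and is secured by the much better ability of the fully substituted carbon to carry positive charge in the migration transition state. Chemoselectivity over the C6 methylene group is also required and rests on strain release, which lets unactivated H2O2 suffice, a reagent that does not epoxidise an isolated 1,1-disubstituted alkene at this temperature, as known from alkenyl cyclobutanones oxidised in the same medium.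

**Step 8**
Reactants: 13 (R)-5-methyl-5-(2-methyleneoctadecyl)dihydrofuran-2(3H)-one
Product: 15 (5S)-5-methyl-5-(2-methyleneoctadecyl)-3-(phenylselanyl)dihydrofuran-2(3H)-one (epimers at the selenium-bearing carbon), via lithium enolate 14 (not isolated)
Conditions: LiN(i-Pr)2, THF, −78 °C; then PhSeBr, −78 °C
Reagents that add atoms: benzeneselenenyl bromide, Br[Se]c1ccccc1
Why: Kinetic enolisation at C2, the only acidic site, and α-selenenylation of the lithium enolate (first half of the selenoxide dehydrogenation) is far faster at −78 °C than addition of PhSeBr to the alkene, and the epimer mixture at C2 is irrelevant because that centre becomes sp2 in step 9.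

**Step 9**
Reactants: 15 (5S)-5-methyl-5-(2-methyleneoctadecyl)-3-(phenylselanyl)dihydrofuran-2(3H)-one
Product: 17 (S)-5-methyl-5-(2-methyleneoctadecyl)furan-2(5H)-one, via selenoxide 16 (not isolated)
Conditions: 30% aq H2O2, pyridine, CH2Cl2, 0 °C → rt
Reagents that add atoms: none
Why: Oxidation occurs selectively at selenium and selenoxide 16 undergoes syn-elimination toward C3, the only neighbouring carbon that bears hydrogen; C4 has no hydrogen, so the butenolide can neither racemise nor tautomerise, and pyridine buffering with short contact at low temperature keeps selenium peracids from touching the alkene.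

**Step 10**
Reactants: 17 (S)-5-methyl-5-(2-methyleneoctadecyl)furan-2(5H)-one
Product: 18 (S)-5-methyl-5-[(R)-2-methyl-2-(triethylsilylperoxy)octadecyl]furan-2(5H)-one
Conditions: Co(acac)2 (10 mol %), Et3SiH, O2 (1 atm), ClCH2CH2Cl, rt; chromatographic separation of the C6 epimers
Reagents that add atoms: dioxygen, O=O; triethylsilane, CC[SiH](CC)CC
Why: Mukaiyama–Isayama hydroperoxysilylation, in which a cobalt hydride transfers hydrogen to the terminal CH2 of the electron-rich alkene (Markovnikov sense), the tertiary C6 radical traps O2 and the cobalt peroxide is silylated while the electron-poor butenolide reacts much more slowly; the planar radical lies too far from C4 for useful facial bias, so both C6 epimers are expected and the (6R)-isomer 18 is secured by chromatography, its assignment to be confirmed by NOE after ring closure.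

**Step 11**
Reactants: 18 (S)-5-methyl-5-[(R)-2-methyl-2-(triethylsilylperoxy)octadecyl]furan-2(5H)-one
Product: 20 (3R,4aS,7aS)-3-hexadecyl-3,4a-dimethyl-4,4a,7,7a-tetrahydro-3H-furo[3,2-c][1,2]dioxin-6-one, via hydroperoxide 19 (not isolated)
Conditions: HCl (cat.), MeOH–CH2Cl2, 0 °C; concentrate; then Et2NH (cat.), CF3CH2OH, rt
Reagents that add atoms: none
Why: Acid methanolysis cleaves the labile O–Si bond and hydroperoxide 19 then adds to C3 of the butenolide under mild amine catalysis (intramolecular oxa-Michael addition, 6-exo-trig); the tether anchored at C4 reaches only the butenolide face that carries C5, which sets C3 as S with a cis ring fusion, and the acidic fluorinated alcohol protonates the enolate before it can attack the O–O bond.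

**Compound list**
1 | octadecanal | CCCCCCCCCCCCCCCCCC=O | starting material
2 | formaldehyde | C=O | starting material
3 | 2-methyleneoctadecanal | CCCCCCCCCCCCCCCCC(=C)C=O | intermediate
4 | 2-methyleneoctadecan-1-ol | CCCCCCCCCCCCCCCCC(=C)CO | intermediate
5 | cyclopentane-1,3-dione | O=C1CCC(=O)C1 | starting material
6 | 2-diazocyclopentane-1,3-dione | [N-]=[N+]=C1C(=O)CCC1=O | intermediate
7 | 2-(oxomethylidene)cyclobutan-1-one (acylketene, not isolated) | O=C=C1CCC1=O | intermediate
8 | 2-methyleneoctadecyl 2-oxocyclobutane-1-carboxylate | CCCCCCCCCCCCCCCCC(=C)COC(=O)C1CCC1=O | intermediate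
9 | iodomethane | CI | starting material
10 | 2-methyleneoctadecyl 1-methyl-2-oxocyclobutane-1-carboxylate (racemic) | CCCCCCCCCCCCCCCCC(=C)COC(=O)C1(C)CCC1=O | intermediate
11 | (R)-2-methyl-2-(2-methyleneoctadecyl)cyclobutan-1-one | CCCCCCCCCCCCCCCCC(=C)C[C@@]1(C)CCC1=O | intermediate
12 | (2R)-1-hydroperoxy-2-methyl-2-(2-methyleneoctadecyl)cyclobutan-1-ol (Criegee perhydrate, not isolated) | CCCCCCCCCCCCCCCCC(=C)C[C@@]1(C)CCC1(O)OO | intermediate
13 | (R)-5-methyl-5-(2-methyleneoctadecyl)dihydrofuran-2(3H)-one | CCCCCCCCCCCCCCCCC(=C)C[C@@]1(C)CCC(=O)O1 | intermediate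
14 | lithium enolate of 13 (not isolated) | CCCCCCCCCCCCCCCCC(=C)C[C@@]1(C)CC=C([O-])O1.[Li+] | intermediate
15 | (5S)-5-methyl-5-(2-methyleneoctadecyl)-3-(phenylselanyl)dihydrofuran-2(3H)-one | CCCCCCCCCCCCCCCCC(=C)C[C@@]1(C)CC([Se]c2ccccc2)C(=O)O1 | intermediate
16 | (5S)-5-methyl-5-(2-methyleneoctadecyl)-3-(phenylseleninyl)dihydrofuran-2(3H)-one (selenoxide, not isolated) | CCCCCCCCCCCCCCCCC(=C)C[C@@]1(C)CC([Se](=O)c2ccccc2)C(=O)O1 | intermediate
17 | (S)-5-methyl-5-(2-methyleneoctadecyl)furan-2(5H)-one | CCCCCCCCCCCCCCCCC(=C)C[C@@]1(C)C=CC(=O)O1 | intermediate
18 | (S)-5-methyl-5-[(R)-2-methyl-2-(triethylsilylperoxy)octadecyl]furan-2(5H)-one | CCCCCCCCCCCCCCCC[C@@](C)(OO[Si](CC)(CC)CC)C[C@@]1(C)C=CC(=O)O1 | intermediate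
19 | (S)-5-[(R)-2-hydroperoxy-2-methyloctadecyl]-5-methylfuran-2(5H)-one (not isolated) | CCCCCCCCCCCCCCCC[C@@](C)(OO)C[C@@]1(C)C=CC(=O)O1 | intermediate
20 | (3R,4aS,7aS)-3-hexadecyl-3,4a-dimethyl-4,4a,7,7a-tetrahydro-3H-furo[3,2-c][1,2]dioxin-6-one | CCCCCCCCCCCCCCCC[C@]1(C)C[C@]2(C)OC(=O)C[C@@H]2OO1 | target

**Step count**
- Total step count: 11.
- Longest linear sequence: 10 (octadecanal through steps 1, 2 and 4–11). Step 3 is a one-step side branch.

**The three steps most likely to fail**

Step 10.
- What may go wrong: O2 captures the tertiary C6 radical from both faces without bias, and the two flexible silyl peroxides may co-elute, so no single epimer is obtained at this stage.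
- Fallback: the separation is moved from the acyclic series to the conformationally locked bicycles. Setting out from 17, the peroxidation product is carried on unseparated. It consists of 18 together with (S)-5-methyl-5-[(S)-2-methyl-2-(triethylsilylperoxy)octadecyl]furan-2(5H)-one F1.
- Methanolysis gives 19 beside (S)-5-[(S)-2-hydroperoxy-2-methyloctadecyl]-5-methylfuran-2(5H)-one F2. Amine-mediated closure then gives 20 beside (3S,4aS,7aS)-3-hexadecyl-3,4a-dimethyl-4,4a,7,7a-tetrahydro-3H-furo[3,2-c][1,2]dioxin-6-one F3.
- The two bicycles differ in whether the hexadecyl chain or the C6 methyl group is axial on ring B. That difference should make silica gel chromatography or crystallisation effective and allows direct NOE assignment. The route is rejoined at 20.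

Step 6.
- What may go wrong: the catalyst may discriminate the faces of the small, flat four-membered enolate insufficiently, which would erode enantiomeric purity.
- Fallback: optical purity is completed by diastereomer separation and no longer depends on catalysis alone. Setting out from scalemic 13 (after step 7), AlMe3-promoted aminolysis with (S)-1-phenylethylamine in CH2Cl2 opens the lactone to (R)-4-hydroxy-4-methyl-6-methylene-N-[(S)-1-phenylethyl]docosanamide F4. The minor enantiomer gives (S)-4-hydroxy-4-methyl-6-methylene-N-[(S)-1-phenylethyl]docosanamide F5.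
- After chromatography or crystallisation, F4 is relactonised with TsOH·H2O in wet THF at 50 °C. This is an acyl transfer that does not touch the C4–O bond. The route is rejoined at 13 as a single enantiomer.

Step 4.
- What may go wrong: ketene dimerisation or thermal breakdown of the diazo diketone may outrun capture by an alcohol that is used only stoichiometrically.
- Fallback: the ester-bearing carbon is attached by enolate acylation, with no ring contraction. Setting out from 4, 1,1'-carbonyldiimidazole in THF at rt gives 2-methyleneoctadecyl 1H-imidazole-1-carboxylate F6.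
- Commercial cyclobutanone is converted with LiN(SiMe3)2 (two equivalents, THF, −78 °C) into lithium cyclobut-1-en-1-olate F7. F6 acylates this enolate at carbon in the absence of a Lewis acid. The route is rejoined at 8.

**Further compounds**
F1 | step 10 | (S)-5-methyl-5-[(S)-2-methyl-2-(triethylsilylperoxy)octadecyl]furan-2(5H)-one | CCCCCCCCCCCCCCCC[C@](C)(OO[Si](CC)(CC)CC)C[C@@]1(C)C=CC(=O)O1
F2 | step 10 | (S)-5-[(S)-2-hydroperoxy-2-methyloctadecyl]-5-methylfuran-2(5H)-one | CCCCCCCCCCCCCCCC[C@](C)(OO)C[C@@]1(C)C=CC(=O)O1
F3 | step 10 | (3S,4aS,7aS)-3-hexadecyl-3,4a-dimethyl-4,4a,7,7a-tetrahydro-3H-furo[3,2-c][1,2]dioxin-6-one | CCCCCCCCCCCCCCCC[C@@]1(C)C[C@]2(C)OC(=O)C[C@@H]2OO1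
F4 | step 6 | (R)-4-hydroxy-4-methyl-6-methylene-N-[(S)-1-phenylethyl]docosanamide | CCCCCCCCCCCCCCCCC(=C)C[C@](C)(O)CCC(=O)N[C@@H](C)c1ccccc1
F5 | step 6 | (S)-4-hydroxy-4-methyl-6-methylene-N-[(S)-1-phenylethyl]docosanamide | CCCCCCCCCCCCCCCCC(=C)C[C@@](C)(O)CCC(=O)N[C@@H](C)c1ccccc1
F6 | step 4 | 2-methyleneoctadecyl 1H-imidazole-1-carboxylate | CCCCCCCCCCCCCCCCC(=C)COC(=O)n1ccnc1
F7 | step 4 | lithium cyclobut-1-en-1-olate | [Li+].[O-]C1=CCC1
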